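## The problem

The target is 4-hydroxy-2-methoxy-6-[(2R)-2-acetoxytridecyl]benzoic acid (12). Its benzene ring (C1–C6) carries the carboxyl carbon C7 on C1, flanked by the methoxy-bearing C2 and by C6, which bears the chain C1′–C13′ with the acetoxy group on C2′. The two ring oxygens are differentiated against their natural reactivity: the oxygen on C2, ortho to the carboxyl group and the less reactive one in any orsellinate, is methylated, while the more reactive oxygen on C4 is free. C2′ is the only stereocentre (R); it is homobenzylic, nothing in the molecule can control it, so it must be set by an absolute method and then carried through without breaking its C–O bond. The compound is the O-acetylated seco acid of a 3-undecyl-3,4-dihydroisocoumarin. Whenever the C2′ oxygen is free and C7 is an acid or ester, the six-membered lactone can close, so the acetate must go on while C7 is masked and C7 must be unmasked without acid, base or heat. Saponification of a di-ortho-substituted benzoate at the end is therefore excluded, and the electron-rich acid is itself prone to protodecarboxylation. The feature that opens the plan is the path C7–C1–C2–C3–C4–C5–C6–C1′–C2′: an unbranched nine-carbon chain with oxygen on alternate carbons (C7, C2, C4, C2′; the oxygen of C6 lost as water), i.e. a folded tetraketide whose ring bond C1–C6 is an aldol bond. If this chain is assembled with the C2 oxygen already methylated and the C4 oxygen masked differently, the ring, its 1,2,3,5-substitution and the O-differentiation are all settled in one operation.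

## Retrosynthesis

**12 from 11.** The two O–benzyl bonds (carboxyl O–CH2Ph and C4 O–CH2Ph) of benzyl 6-[(2R)-2-acetoxytridecyl]-4-(benzyloxy)-2-methoxybenzoate 11 are cut last. A methyl or tert-butyl ester would need hydroxide, a thiolate or strong acid, each of which removes the acetate, closes the lactone or decarboxylates the acid. Hydrogenolysis is neutral and frees acid and phenol together. The forward reaction only has to spare the C2′–OAc bond, which is homobenzylic and not benzylic.

**11 from 10 from 9.** The acetyl–oxygen bond is cut back to alcohol 10, and 10 is traced to its silyl ether 9. The C2′ oxygen must be blocked while the ring is built under alkoxide, and must stay blocked until C7 is a hindered benzyl ester and the phenol is capped. The forward steps ask that 10 is freed without base and acetylated before it can lactonise.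

**9 from 8.** The C4 O–benzyl bond is cut. The phenol of 8 is the only acidic hydroxyl, so the forward etherification has no selectivity problem.

**8 from 6 via 7 (key disconnection).** Two bonds are cut: the ring bond C1–C6 (an aldol bond) and the C7–O bond of the benzyl ester. This gives the acyclic benzyl 3-methoxy-5,7-dioxo-enoate 7, which is the ring-opened form of pyranone 6.
- In 6 the lactone carbonyl is C7, pyranone C3 is C1, the enol-ether carbon C4 (OMe) is C2, pyranone C6 with the ring oxygen is C4, the exocyclic CH2 is C5 and the side-chain ketone is C6.
- Cuts at the chain–arene bonds (C6–C1′ or C1′–C2′) leave a fully substituted arene to be made and the two oxygens to be told apart. This cut makes the arene and carries the methyl group on the right oxygen from the outset.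
- Precursor 6 has no benzene ring and comes from one C–C bond formation between two simple pieces.
- The forward reaction must open the lactone with benzyl alkoxide, fold in the aldol sense (not the Claisen sense) and keep the enol-ether methyl group.

**6 from 3 and 4 via 5.** The bond between the exocyclic CH2 of the pyranone and the ketone carbon (target C5–C6) is cut. This gives the lithium dienolate 5 of commercial 4-methoxy-6-methyl-2H-pyran-2-one 4 and methyl (3R)-3-silyloxytetradecanoate 3. The pyranone supplies six of the nine chain carbons with both oxygens already differentiated; the ester supplies C6, C1′, C2′ and the undecyl chain with the stereocentre in place. The forward crossed Claisen condensation must occur at the exocyclic carbon and must not enolise 3.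

**3 from 2 from 1.** The Si–O bond is cut, then the C3–H bond of methyl (3R)-3-hydroxytetradecanoate 2, back to commercial methyl 3-oxotetradecanoate 1. The stereocentre is set by catalytic asymmetric hydrogenation of a β-keto ester, the most reliable way to a β-hydroxy ester with an n-alkyl chain.

## Roads not taken

**Alternative 1:** Cut the C1′–C2′ bond; this is the route most chemists would draw first. The forward key step is lateral lithiation of methyl 4-(benzyloxy)-2-methoxy-6-methylbenzoate A1 and addition of the benzylic anion to dodecanal. The alkoxide closes at once onto the ester to give 6-(benzyloxy)-8-methoxy-3-undecyl-3,4-dihydroisocoumarin A2.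
- The addition has no source of asymmetry, so A2 is racemic and C2′ would need correction by oxidation–reduction or resolution.
- A1 is not bought; its preparation spends steps on exactly the O-differentiation (benzylation of the para oxygen, methylation of the chelated ortho oxygen) that the pyranone already contains.
- The product is the lactone, which would have to be hydrolysed and the hydroxy carboxylate re-esterified before acetylation.
- The chosen plan never closes the lactone and sets C2′ by a catalytic hydrogenation.

**Alternative 2:** Cut the C6–C1′ bond. The forward key step is bromine–magnesium exchange on benzyl 4-(benzyloxy)-2-bromo-6-methoxybenzoate A4 and copper-catalysed opening of (2R)-2-undecyloxirane A3 at its CH2 group. The alkoxide would again lactonise, to (3R)-6-(benzyloxy)-8-methoxy-3-undecyl-3,4-dihydroisocoumarin A5.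
- The stereocentre comes cleanly from the epoxide, but A3 needs a hydrolytic kinetic resolution that discards half of the material.
- A4 has bromine meta to both oxygens, where electrophilic bromination does not go. It needs a longer construction in which two nearly equivalent ring positions (ortho to OMe, ortho to OBn) must be told apart.
- The lactone problem of Alternative 1 returns with A5.
- In the chosen plan no regiochemical choice is made on a preformed arene.

**Alternative 3:** Keep the aldol ring construction but mask the chain as a dioxinone: 6-[(6R)-6-(silyloxy)-2,4-dioxoheptadecyl]-2,2-dimethyl-4H-1,3-dioxin-4-one A6. Thermolysis in the presence of benzyl alcohol (acylketene trapping) and aldol aromatisation would give benzyl 2,4-dihydroxy-6-[(2R)-2-(silyloxy)tridecyl]benzoate A7.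
- This also delivers the benzyl ester directly and avoids alkoxide.
- A6 needs two successive C-acylations to build its chain; the pyranone route needs one.
- A7 has both phenols free. The target needs methyl on the chelated, less reactive C2 oxygen and nothing on the C4 oxygen, so benzylation at C4 and then methylation at C2 would be needed to reach 9 (two more steps).
- In 6 the methyl group is already on the right oxygen, because that oxygen is an enol ether and the other is the lactone oxygen.

Key step: step 4

Assumption: the given descriptor is read as (R) at C2′ (priorities O > C1′ > C3′ > H); compounds 1 and 4 and sodium benzyloxide in benzyl alcohol are taken as articles of commerce.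

## Route

Step 1
Reactants: 1 methyl 3-oxotetradecanoate
Product: 2 methyl (3R)-3-hydroxytetradecanoate
Conditions: H2 (10 bar), RuCl2[(R)-BINAP] (0.1 mol %), MeOH, 50 °C
Reagents that add atoms: none
Why: Noyori asymmetric hydrogenation of a β-keto ester; the ester carbonyl chelates ruthenium and the (R)-BINAP ligand directs hydride to the face that gives the (3R)-alcohol, as for other 3-oxoalkanoates with n-alkyl chains. This sets the only stereocentre of the target.

Step 2
Reactants: 2 methyl (3R)-3-hydroxytetradecanoate
Product: 3 methyl (3R)-3-[(tert-butyldimethylsilyl)oxy]tetradecanoate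
Conditions: TBSCl, imidazole, DMF, rt
Reagents that add atoms: tert-butyldimethylsilyl chloride, CC(C)(C)[Si](C)(C)Cl
Why: Standard silylation of a secondary alcohol. The silyl ether blocks retro-aldol cleavage, β-elimination and hemiketal formation in steps 3 and 4 and keeps the oxygen away from the ester until the acetate is on.

Step 3
Reactants: 3 methyl (3R)-3-[(tert-butyldimethylsilyl)oxy]tetradecanoate; 4 4-methoxy-6-methyl-2H-pyran-2-one
Product: 6 6-[(4R)-4-[(tert-butyldimethylsilyl)oxy]-2-oxopentadecyl]-4-methoxy-2H-pyran-2-one, via lithiated pyranone 5 (not isolated)
Conditions: 4 (2.2 equiv), LiN(SiMe3)2 (2.3 equiv), THF, −78 °C; then 3, −78 to −40 °C; AcOH, −78 °C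
Reagents that add atoms: none
Why: Crossed Claisen condensation: the amide base removes a proton from the C6 methyl group of 4 (vinylogous enolisation) and dienolate 5 acylates at its exocyclic carbon, which restores the pyranone. The second equivalent of 5 is consumed in deprotonating the more acidic product; this also protects the new ketone from further addition and from β-elimination. The stereocentre is β to the carbonyl group and is untouched.

Step 4
Reactants: 6 6-[(4R)-4-[(tert-butyldimethylsilyl)oxy]-2-oxopentadecyl]-4-methoxy-2H-pyran-2-one
Product: 8 benzyl 4-hydroxy-2-methoxy-6-[(2R)-2-[(tert-butyldimethylsilyl)oxy]tridecyl]benzoate, via ring-opened benzyl dioxoenoate 7 (not isolated)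
Conditions: NaOCH2Ph (1.0 M in PhCH2OH, 4 equiv), THF, 50 °C; then AcOH, 0 °C
Reagents that add atoms: sodium benzyloxide, [Na+].[O-]Cc1ccccc1; benzyl alcohol, OCc1ccccc1
Why: Benzyloxide adds to the lactone carbonyl of 6 and the ring opens, the C6 oxygen leaving as part of a 1,3-diketonate, to give the acyclic masked triketo ester 7; proton transfer in the alcohol medium moves the charge to the vinylogous anion that runs from the C5 carbonyl through C4 and the C2=C3 enol ether to the ester (chain numbering of 7). The carbon α to the ester (chain C2) then adds to the C7 ketone in a 6-(enolexo)-exo-trig aldol closure that forms the arene C1–C6 bond, and loss of water and enolisation give the phenoxide of 8, which makes the sequence irreversible. The closest known reaction type is the methoxide- or hydroxide-induced isomerisation of 6-(2-oxoalkyl)-4-methoxy-2-pyranones into 2-O-methylresorcylates, the laboratory counterpart of polyketide aldol folding; only the alkoxide is changed, so that the ester is formed directly as a benzyl ester. No stereocentre is formed, and chain C9 (the later C2′) is not α to any carbonyl group and cannot epimerise. Two selectivities are needed. Aldol folding (C2 to C7) must win over Claisen folding (C6 to C1) and over O-cyclisation to a 4-pyranone: the methyl enol ether secures this, because it makes C1 a vinylogous carbonate of low electrophilicity and C2 the nucleophilic end of the dienolate, while the C7 ketone is the only carbonyl group outside the anion. The methoxy group must stay on C3 and not be exchanged for benzyloxy by addition–elimination: 6 rests as its delocalised anion, which resists conjugate attack, and 7 has a six-membered intramolecular closure open to it as soon as it forms. The silyl ether keeps the C9 oxygen from retro-aldol cleavage, β-elimination and hemiketal formation during the fold.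

Step 5
Reactants: 8 benzyl 4-hydroxy-2-methoxy-6-[(2R)-2-[(tert-butyldimethylsilyl)oxy]tridecyl]benzoate
Product: 9 benzyl 4-(benzyloxy)-2-methoxy-6-[(2R)-2-[(tert-butyldimethylsilyl)oxy]tridecyl]benzoate
Conditions: BnBr, K2CO3, acetone, 50 °C
Reagents that add atoms: benzyl bromide, BrCc1ccccc1
Why: Williamson etherification of the only acidic hydroxyl, a phenol para to the ester. The benzyl ether keeps the phenol from being acetylated in step 7 and leaves together with the benzyl ester in step 8.

Step 6
Reactants: 9 benzyl 4-(benzyloxy)-2-methoxy-6-[(2R)-2-[(tert-butyldimethylsilyl)oxy]tridecyl]benzoate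
Product: 10 benzyl 4-(benzyloxy)-6-[(2R)-2-hydroxytridecyl]-2-methoxybenzoate
Conditions: HF·pyridine, pyridine, THF, 0 °C to rt
Reagents that add atoms: none
Why: Fluoride-induced Si–O cleavage under buffered, weakly acidic conditions. No alkoxide is formed, so closure of the lactone onto the twisted, di-ortho-substituted benzyl ester should be slow; the C–O bond of the stereocentre is not touched. The product is used at once.

Step 7
Reactants: 10 benzyl 4-(benzyloxy)-6-[(2R)-2-hydroxytridecyl]-2-methoxybenzoate
Product: 11 benzyl 6-[(2R)-2-acetoxytridecyl]-4-(benzyloxy)-2-methoxybenzoate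
Conditions: Ac2O, DMAP (cat.), pyridine, CH2Cl2, 0 °C
Reagents that add atoms: acetic anhydride, CC(=O)OC(C)=O
Why: DMAP-catalysed acylation of a secondary alcohol, fast at 0 °C and expected to outrun lactonisation. The configuration is retained because only the O–H bond is broken.

Step 8
Reactants: 11 benzyl 6-[(2R)-2-acetoxytridecyl]-4-(benzyloxy)-2-methoxybenzoate
Product: 12 4-hydroxy-2-methoxy-6-[(2R)-2-acetoxytridecyl]benzoic acid
Conditions: H2 (1 atm), Pd/C (10 wt %), EtOAc, rt
Reagents that add atoms: none
Why: Hydrogenolysis of the benzyl ester and the aryl benzyl ether frees acid and phenol together under neutral conditions, so the acetate neither migrates nor is displaced by lactonisation. The C2′–OAc bond is homobenzylic and is not cleaved; the product is isolated without heating to avoid decarboxylation.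

## Compound list

1 | methyl 3-oxotetradecanoate | CCCCCCCCCCCC(=O)CC(=O)OC | starting material
2 | methyl (3R)-3-hydroxytetradecanoate | CCCCCCCCCCC[C@H](CC(=O)OC)O | intermediate
3 | methyl (3R)-3-[(tert-butyldimethylsilyl)oxy]tetradecanoate | CCCCCCCCCCC[C@H](CC(=O)OC)O[Si](C)(C)C(C)(C)C | intermediate
4 | 4-methoxy-6-methyl-2H-pyran-2-one | Cc1cc(OC)cc(=O)o1 | starting material
5 | lithium dienolate of 4 (6-(lithiomethyl)-4-methoxy-2H-pyran-2-one) | [Li+].[CH2-]c1cc(OC)cc(=O)o1 | intermediate
6 | 6-[(4R)-4-[(tert-butyldimethylsilyl)oxy]-2-oxopentadecyl]-4-methoxy-2H-pyran-2-one | CCCCCCCCCCC[C@H](CC(=O)Cc1cc(OC)cc(=O)o1)O[Si](C)(C)C(C)(C)C | intermediate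
7 | benzyl (2E,9R)-9-[(tert-butyldimethylsilyl)oxy]-3-methoxy-5,7-dioxoicos-2-enoate | CCCCCCCCCCC[C@H](CC(=O)CC(=O)C/C(OC)=C\C(=O)OCc1ccccc1)O[Si](C)(C)C(C)(C)C | intermediate
8 | benzyl 4-hydroxy-2-methoxy-6-[(2R)-2-[(tert-butyldimethylsilyl)oxy]tridecyl]benzoate | CCCCCCCCCCC[C@H](Cc1cc(O)cc(OC)c1C(=O)OCc2ccccc2)O[Si](C)(C)C(C)(C)C | intermediate
9 | benzyl 4-(benzyloxy)-2-methoxy-6-[(2R)-2-[(tert-butyldimethylsilyl)oxy]tridecyl]benzoate | CCCCCCCCCCC[C@H](Cc1cc(OCc2ccccc2)cc(OC)c1C(=O)OCc3ccccc3)O[Si](C)(C)C(C)(C)C | intermediate
10 | benzyl 4-(benzyloxy)-6-[(2R)-2-hydroxytridecyl]-2-methoxybenzoate | CCCCCCCCCCC[C@H](Cc1cc(OCc2ccccc2)cc(OC)c1C(=O)OCc3ccccc3)O | intermediate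
11 | benzyl 6-[(2R)-2-acetoxytridecyl]-4-(benzyloxy)-2-methoxybenzoate | CCCCCCCCCCC[C@H](Cc1cc(OCc2ccccc2)cc(OC)c1C(=O)OCc3ccccc3)OC(C)=O | intermediate
12 | 4-hydroxy-2-methoxy-6-[(2R)-2-acetoxytridecyl]benzoic acid | CCCCCCCCCCC[C@H](Cc1cc(O)cc(OC)c1C(=O)O)OC(C)=O | target

## Step count and risk

Total steps: 8. Longest linear sequence: 8 steps (1 to 12); pyranone 4 is bought and enters at step 3.

**Step 4 (key step).** The most likely failure is exchange of the enol-ether methoxy group for benzyloxy by conjugate addition–elimination of benzyloxide before the ring closes; the methoxide so released could also enter the ester position. Less likely are folding in the Claisen sense and slow loss of the silyl group to warm alkoxide. Fallback, from 6: the fold is run with Mg(OMe)2 in methanol at reflux, where any exchange is degenerate, to give methyl 4-hydroxy-2-methoxy-6-[(2R)-2-[(tert-butyldimethylsilyl)oxy]tridecyl]benzoate F1. Benzylation of the phenol (BnBr, K2CO3) gives methyl 4-(benzyloxy)-2-methoxy-6-[(2R)-2-[(tert-butyldimethylsilyl)oxy]tridecyl]benzoate F2. The methyl ester is then cleaved at its methyl carbon with LiSPr in DMF (SN2, indifferent to the shielding of the carbonyl group) to 4-(benzyloxy)-2-methoxy-6-[(2R)-2-[(tert-butyldimethylsilyl)oxy]tridecyl]benzoic acid F3. Benzylation of its carboxylate (BnBr, K2CO3, DMF) returns to the route at 9. The benzyl ester is then made by ester interchange after the fold instead of in it, at the price of two steps.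

**Step 3.** The most likely failures are enolisation of ester 3 by the dienolate followed by β-elimination of silanolate, and incomplete acylation because the product quenches the nucleophile. Fallback, from 3: reduction with (i-Bu)2AlH at −78 °C gives (3R)-3-[(tert-butyldimethylsilyl)oxy]tetradecanal F4. Aldol addition of 5 (an aldehyde cannot be enolised into elimination as easily and needs one equivalent of anion) gives 6-[(4R)-4-[(tert-butyldimethylsilyl)oxy]-2-hydroxypentadecyl]-4-methoxy-2H-pyran-2-one F5 as a mixture of carbinol epimers, which does not matter. Oxidation with Dess–Martin periodinane returns to the route at 6.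

**Step 6.** The most likely failure is lactonisation: the freed C2′ hydroxyl attacks the benzyl ester in a six-membered closure with loss of benzyl alcohol, during desilylation, on silica or in the first moments of step 7. Fallback, from 9: the silyl ether is converted directly into the acetate with Ac2O and catalytic Cu(OTf)2 in CH2Cl2 at 0 °C. The oxygen is acylated as the silicon leaves, the free hydroxy ester is never present, and the route is rejoined at 11 without any new compound.

## Further compounds

F1 | step 4 | methyl 4-hydroxy-2-methoxy-6-[(2R)-2-[(tert-butyldimethylsilyl)oxy]tridecyl]benzoate | CCCCCCCCCCC[C@H](Cc1cc(O)cc(OC)c1C(=O)OC)O[Si](C)(C)C(C)(C)C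
F2 | step 4 | methyl 4-(benzyloxy)-2-methoxy-6-[(2R)-2-[(tert-butyldimethylsilyl)oxy]tridecyl]benzoate | CCCCCCCCCCC[C@H](Cc1cc(OCc2ccccc2)cc(OC)c1C(=O)OC)O[Si](C)(C)C(C)(C)C
F3 | step 4 | 4-(benzyloxy)-2-methoxy-6-[(2R)-2-[(tert-butyldimethylsilyl)oxy]tridecyl]benzoic acid | CCCCCCCCCCC[C@H](Cc1cc(OCc2ccccc2)cc(OC)c1C(=O)O)O[Si](C)(C)C(C)(C)C
F4 | step 3 | (3R)-3-[(tert-butyldimethylsilyl)oxy]tetradecanal | CCCCCCCCCCC[C@H](CC=O)O[Si](C)(C)C(C)(C)C
F5 | step 3 | 6-[(4R)-4-[(tert-butyldimethylsilyl)oxy]-2-hydroxypentadecyl]-4-methoxy-2H-pyran-2-one (both carbinol epimers) | CCCCCCCCCCC[C@H](CC(O)Cc1cc(OC)cc(=O)o1)O[Si](C)(C)C(C)(C)C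
F0 | step 6 | none | none
A1 | alternative 1 | methyl 4-(benzyloxy)-2-methoxy-6-methylbenzoate | COC(=O)c1c(C)cc(OCc2ccccc2)cc1OC
A2 | alternative 1 | 6-(benzyloxy)-8-methoxy-3-undecyl-3,4-dihydro-1H-isochromen-1-one (racemic) | CCCCCCCCCCCC1Cc2cc(OCc3ccccc3)cc(OC)c2C(=O)O1
A3 | alternative 2 | (2R)-2-undecyloxirane | CCCCCCCCCCC[C@@H]1CO1
A4 | alternative 2 | benzyl 4-(benzyloxy)-2-bromo-6-methoxybenzoate | COc1cc(OCc2ccccc2)cc(Br)c1C(=O)OCc3ccccc3
A5 | alternative 2 | (3R)-6-(benzyloxy)-8-methoxy-3-undecyl-3,4-dihydro-1H-isochromen-1-one | CCCCCCCCCCC[C@@H]1Cc2cc(OCc3ccccc3)cc(OC)c2C(=O)O1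
A6 | alternative 3 | 6-[(6R)-6-[(tert-butyldimethylsilyl)oxy]-2,4-dioxoheptadecyl]-2,2-dimethyl-4H-1,3-dioxin-4-one | CCCCCCCCCCC[C@H](CC(=O)CC(=O)CC1=CC(=O)OC(C)(C)O1)O[Si](C)(C)C(C)(C)C
A7 | alternative 3 | benzyl 2,4-dihydroxy-6-[(2R)-2-[(tert-butyldimethylsilyl)oxy]tridecyl]benzoate | CCCCCCCCCCC[C@H](Cc1cc(O)cc(O)c1C(=O)OCc2ccccc2)O[Si](C)(C)C(C)(C)C
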